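## Analysis of the target

Compound 29 is a heliangolide. Ring A is the ten-membered carbocycle C1–C10, ring B the α-methylene-γ-butyrolactone (O–C6, C7, C11, C12, exocyclic C11=C13) trans-fused across C6–C7, and ring C the oxirane on C1/C10. C4=C5 is a Z-trisubstituted alkene, O3 carries an isovalerate and O8 a (2R,3S)-2,3-dimethyloxirane-2-carboxylate, whose two methyl groups are cis (an epoxidized tiglate). Ring A holds six stereocentres (1R,3S,6R,7R,8R,10R): C6, C7 and C8 are contiguous (H6 and H7 anti, O6 and O8 1,3-anti), C3 is separated from them by the alkene, and C1/C10 are the trans-epoxide of a former E-alkene. The two centres of the acyl group are remote from the core and must be set by catalysis. The sensitive groups are the exocyclic enoate (no late nucleophile or strong base), two epoxides and a 1,5-diene that cyclize transannularly under acid, and two different esters that can migrate between O6 and O8. The difficulty is a medium ring with two trisubstituted alkenes of opposite geometry, whose end-to-end closure is strained, and five oxygenated carbons that must be told apart. The feature that invites the strategy: C1–C6, with the cis C4=C5 bond, the oxygens on C3 and C6 and the branch C10(C14)–C9 on C1, are the atoms of a 4-oxygenated 6-isopropenyl-3-methylcyclohex-2-enone (carvone after 1,3-transposition), and C8=C7–C6(O)–C1–C10=C9, read through ring C, is the retron of an oxy-Cope rearrangement. Cutting C8–C9 and drawing C1–C6 therefore turns ring A into a cyclohexene in which the Z-alkene is fixed by the ring, plus a four-carbon alkenyl unit (C7, C8, C11–C13).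

## Retrosynthetic reasoning

29 ⇒ 28. The two C–O bonds of ring C are cut first, because the oxirane is the most acid-sensitive group. In 28, C1=C10 is the only electron-rich alkene (C4=C5 lies between two acyloxy carbons, C11=C13 is conjugated), so an electrophilic epoxidation only has to choose the outer face of the E-alkene.

28 ⇒ 27 ⇒ 24. The O3–acyl bond is cut, then ring B is opened by oxidation level and not at a C–C bond: 27 arises from triol 24 by oxidation of the primary allylic alcohol C12 and capture by O6. This avoids enolate methylenation of a lactone beside two esters. It requires that O8 is already acylated, so that only O6 can close.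

24 ⇒ 23 ⇒ 19 + 22. The C6–H bond and the O8–acyl bond are cut together. Aldehyde 22 is bound to O8 of β-hydroxy ketone 19, passes its hydride to C6 and remains as the ester. One step sets C6 anti to C8, tells O6 from O8 and brings in the acyl group.

19 ⇒ 18. O8 is exchanged for silicon (C–Si to C–O with retention). An oxygen on C8 would sit β to the enolate formed in the ring expansion and would be eliminated; silicon cannot leave.

18 ⇒ 15. This is the key disconnection: C8–C9 is cut and C6–C1 is drawn, which gives the 1,5-diene alkoxide of carbinol 15. Gained are ring A from a six-membered ring, the E-alkene C1=C10, the stereocentres C8 and C7, and the Z-alkene for free. The forward reaction needs a chair transition state, which the trans arrangement of the two alkenyl groups and the E-vinylsilane provide.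

15 ⇒ 6 + 12. The C6–C7 bond is cut: the alkenyl metal from stannane 12 adds to ketone 6 anti to the isopropenyl group.

12 ⇒ 11 ⇒ 8 + 10; 8 ⇐ 7; 10 ⇐ 9. C7–Sn and C8–H come from a syn hydrostannation, which places silicon trans to tin and so cis to the C11 unit. The C7–C11 bond comes from an sp–sp2 coupling, and the C–Si bond from substitution at silicon.

6 ⇒ 5 ⇒ 4 ⇒ 2 ⇒ 1. The C6 carbonyl comes from allylic oxidation. The C3 oxygen and the position of C4=C5 come from epoxidation and 1,3-transposition of carvone 1, which gives the trans relationship of O3 and the isopropenyl group.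

22 ⇒ 21 ⇒ 20. The aldehyde comes from the epoxy alcohol, and that from asymmetric epoxidation of allylic alcohol 20.

## Alternatives that were turned down

Alternative 1: the textbook cut of C6–C7 together with the lactone C–O bond. The seco aldehyde–allylic bromide A1 would be cyclized by an intramolecular Barbier or Nozaki–Hiyama–Kishi allylation (CrCl2 or Zn) to the lactone A2. It was turned down for three reasons. A1 needs C3, C8, the Z-enal and the E-alkene to be built one by one in an open chain. The key step then forms a single C–C bond at high dilution. It must set C6 and C7 through a floppy ten-membered transition state in which only C8 is near.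

Alternative 2: cut of C4=C5. Diene A3, with ring B already in place, would be closed by ring-closing metathesis (second-generation Grubbs catalyst) to A2. It was turned down because a trisubstituted alkene inside a strained ten-membered ring forms poorly. The required Z geometry is not under control, and the carbene can also engage C11=C13 and C1=C10. Oligomers are the likely outcome.

Alternative 3: the bare skeleton first. The deoxy heliangolide A4 would be oxidized late at C3 and C8 to the diol A5. It was turned down because allylic oxidation (SeO2) of the C4=C5 unit favours C15 over C3, and because C8 is an unactivated methylene that no directing group reaches. The two hardest oxygenated centres would be left to the least selective steps.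

Key step: step 10

Remark: ring atoms are numbered as in germacranes (C1–C10 in ring A, C11–C13 in the lactone, C14 on C10, C15 on C4); 1, 7, 9 and 20 are taken as commercial.

## Route

Step 1
Reactants: 1 (S)-carvone
Product: 2 (1S,4S,6S)-1-methyl-4-(prop-1-en-2-yl)-7-oxabicyclo[4.1.0]heptan-2-one
Conditions: 30% H2O2, NaOH (cat.), MeOH, 0 °C
Reagents that add atoms: hydrogen peroxide, OO
Why: Nucleophilic (Weitz–Scheffer) epoxidation of the enone; the hydroperoxide adds anti to the isopropenyl group, so the oxirane is trans to it and the isopropenyl alkene is untouched.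

Step 2
Reactants: 2 (1S,4S,6S)-1-methyl-4-(prop-1-en-2-yl)-7-oxabicyclo[4.1.0]heptan-2-one
Product: 4 (1S,5R)-trans-carveol, via epoxy hydrazone 3 (not isolated)
Conditions: N2H4·H2O, AcOH (cat.), MeOH, 0 °C to rt
Reagents that add atoms: none
Why: Wharton transposition: the hydrazone of the α,β-epoxy ketone fragments with loss of N2 to the transposed allylic alcohol. The epoxide C–O bond at the carbinol carbon is kept, so the hydroxyl is trans to the isopropenyl group.

Step 3
Reactants: 4 (1S,5R)-trans-carveol
Product: 5 tert-butyldimethylsilyl ether of (1S,5R)-trans-carveol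
Conditions: TBSCl, imidazole, DMF, rt
Reagents that add atoms: tert-butyl(chloro)dimethylsilane, CC(C)(C)[Si](C)(C)Cl
Why: Standard silylation of a secondary allylic alcohol; the ether has to survive organolithium, KH and peroxide later.

Step 4
Reactants: 5 tert-butyldimethylsilyl ether of (1S,5R)-trans-carveol
Product: 6 (4S,6R)-4-(tert-butyldimethylsilyloxy)-3-methyl-6-(prop-1-en-2-yl)cyclohex-2-en-1-one
Conditions: CrO3, 3,5-dimethylpyrazole, CH2Cl2, −20 °C
Reagents that add atoms: chromium trioxide, O=[Cr](=O)=O
Why: Allylic oxidation of the only ring allylic methylene to the enone; the other ring allylic carbon carries the silyl ether. The non-basic medium should leave the new α-stereocentre (later C1) unepimerized.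

Step 5
Reactants: 7 2-bromoprop-2-en-1-ol
Product: 8 (2-bromoprop-2-en-1-yloxy)tri(propan-2-yl)silane
Conditions: TIPSCl, imidazole, CH2Cl2, rt
Reagents that add atoms: chlorotri(propan-2-yl)silane, CC(C)[Si](Cl)(C(C)C)C(C)C
Why: Silylation; the bulky triisopropylsilyl group is chosen so that it does not migrate from oxygen to the neighbouring carbanion in step 9.

Step 6
Reactants: 9 tert-butoxy(chloro)diphenylsilane
Product: 10 tert-butoxy(ethynyl)diphenylsilane
Conditions: HC≡CMgBr, THF, 0 °C to rt
Reagents that add atoms: ethynylmagnesium bromide, C#C[Mg]Br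
Why: Substitution of chloride at silicon by the Grignard reagent; the tert-butoxy group stays and later makes the C–Si bond oxidizable.

Step 7
Reactants: 8 (2-bromoprop-2-en-1-yloxy)tri(propan-2-yl)silane; 10 tert-butoxy(ethynyl)diphenylsilane
Product: 11 tert-butoxy(diphenyl)[3-(triisopropylsilyloxymethyl)but-3-en-1-ynyl]silane
Conditions: PdCl2(PPh3)2 (cat.), CuI (cat.), iPr2NH, THF, rt to 45 °C
Reagents that add atoms: none
Why: Sonogashira coupling of a vinyl bromide with a terminal alkyne; it forms the later C7–C11 bond.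

Step 8
Reactants: 11 tert-butoxy(diphenyl)[3-(triisopropylsilyloxymethyl)but-3-en-1-ynyl]silane
Product: 12 tert-butoxy(diphenyl)[(1E)-2-(tributylstannyl)-3-(triisopropylsilyloxymethyl)buta-1,3-dienyl]silane
Conditions: Bu3SnH, PdCl2(PPh3)2 (cat.), THF, 0 °C to rt
Reagents that add atoms: tributylstannane, CCCC[SnH](CCCC)CCCC
Why: Palladium-catalysed syn hydrostannation; tin goes to the alkyne carbon remote from the bulky silyl group and next to the vinyl group, hydrogen to the silyl-bearing carbon. Silicon therefore ends trans to tin and cis to the C11 unit.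

Step 9
Reactants: 12 tert-butoxy(diphenyl)[(1E)-2-(tributylstannyl)-3-(triisopropylsilyloxymethyl)buta-1,3-dienyl]silane; 6 (4S,6R)-4-(tert-butyldimethylsilyloxy)-3-methyl-6-(prop-1-en-2-yl)cyclohex-2-en-1-one
Product: 15 (1R,4S,6R)-1-[(1E)-1-(tert-butoxydiphenylsilyl)-3-(triisopropylsilyloxymethyl)buta-1,3-dien-2-yl]-4-(tert-butyldimethylsilyloxy)-3-methyl-6-(prop-1-en-2-yl)cyclohex-2-en-1-ol, via dienyllithium 13 (not isolated), via dienylcerium dichloride 14 (not isolated)
Conditions: n-BuLi, THF, −78 °C; CeCl3, −78 °C; then 6, −78 °C; aq. NH4Cl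
Reagents that add atoms: none
Why: Tin–lithium exchange with retention of alkene geometry, then transmetalation to the less basic organocerium to suppress enolization of 6. The sp2 nucleophile adds 1,2 from the face anti to the adjacent isopropenyl group, which gives the trans-1,2-dialkenyl carbinol (new centre C6, R).

Step 10
Reactants: 15 (1R,4S,6R)-1-[(1E)-1-(tert-butoxydiphenylsilyl)-3-(triisopropylsilyloxymethyl)buta-1,3-dien-2-yl]-4-(tert-butyldimethylsilyloxy)-3-methyl-6-(prop-1-en-2-yl)cyclohex-2-en-1-ol
Product: 18 (1(10)E,4Z)-8β-(tert-butoxydiphenylsilyl)-3β-(tert-butyldimethylsilyloxy)-12-(triisopropylsilyloxy)-7αH-germacra-1(10),4,11(13)-trien-6-one, via potassium alkoxide 16 (not isolated), via potassium enolate 17 (not isolated)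
Conditions: KH, 18-crown-6, THF, 0 to 55 °C; then AcOH/THF, −78 °C
Reagents that add atoms: none
Why: Deprotonation gives alkoxide 16, whose 3-oxido-1,5-diene C8=C7–C6(O)–C1–C10=C9 undergoes the [3,3]-sigmatropic shift (anionic oxy-Cope): C6–C1 breaks, C8–C9 forms, and enolate 17 is quenched cold. The closest known reaction type is the anionic oxy-Cope ring expansion of trans-1,2-dialkenylcyclohex-2-en-1-ols derived from 6-isopropenylcyclohexenones, which gives (E,Z)-cyclodecadienones. Ring A is closed by a four-atom ring expansion of the cyclohexene through a chair transition state, not end to end; both ring bonds (C6–C5 and C1–C2) are equatorial on that chair because the two alkenyl groups are trans. C1=C10 comes out E because C2 is equatorial, and C4=C5 stays Z because it was a ring alkene. C8 is set by chirality transfer from C1 and C6 through the chair: the silyl group, trans to C6 on the alkene, is equatorial, which fixes the C8–Si bond where the 8β-oxygen has to be. C7 is set in the quench: the tetrasubstituted E-enolate is planar-chiral and cannot turn through the ring, so the proton enters from the outer face and H7 ends α. The step must prefer this 1,5-diene over the one through the ring alkene C4=C5, which would need a bridged boat, and the β-substituent must survive: silicon is no leaving group, and being trans to the alkoxide it cannot be attacked by O6 before the shift. The C11=C13 vinyl group conjugates with the forming enolate and should lower the barrier.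

Step 11
Reactants: 18 (1(10)E,4Z)-8β-(tert-butoxydiphenylsilyl)-3β-(tert-butyldimethylsilyloxy)-12-(triisopropylsilyloxy)-7αH-germacra-1(10),4,11(13)-trien-6-one
Product: 19 (1(10)E,4Z)-3β-(tert-butyldimethylsilyloxy)-8β-hydroxy-12-(triisopropylsilyloxy)-7αH-germacra-1(10),4,11(13)-trien-6-one
Conditions: 30% H2O2, KF, KHCO3, THF/MeOH, 0 °C to rt
Reagents that add atoms: hydrogen peroxide, OO
Why: Tamao oxidation of the alkoxysilane: the C8–Si bond becomes C8–OH with retention. The conditions are free of acid and of electrophilic oxidant, so the trisubstituted alkenes are not touched, and the β,β-disubstituted enone should resist the weakly basic peroxide.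

Step 12
Reactants: 20 (E)-2-methylbut-2-en-1-ol
Product: 21 [(2S,3S)-2,3-dimethyloxiran-2-yl]methanol
Conditions: Ti(OiPr)4 (cat.), L-(+)-diethyl tartrate (cat.), t-BuOOH, 4 Å MS, CH2Cl2, −20 °C
Reagents that add atoms: tert-butyl hydroperoxide, CC(C)(C)OO
Why: Sharpless asymmetric epoxidation; with the L-(+)-tartrate the oxygen is delivered to the face that gives the (2S,3S) epoxy alcohol, and the E-alkene keeps the two methyl groups cis.

Step 13
Reactants: 21 [(2S,3S)-2,3-dimethyloxiran-2-yl]methanol
Product: 22 (2R,3S)-2,3-dimethyloxirane-2-carbaldehyde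
Conditions: Dess–Martin periodinane, NaHCO3, CH2Cl2, 0 °C to rt
Reagents that add atoms: none
Why: Buffered Dess–Martin oxidation of the primary alcohol; the α-carbon is quaternary, so the aldehyde cannot epimerize or enolize.

Step 14
Reactants: 19 (1(10)E,4Z)-3β-(tert-butyldimethylsilyloxy)-8β-hydroxy-12-(triisopropylsilyloxy)-7αH-germacra-1(10),4,11(13)-trien-6-one; 22 (2R,3S)-2,3-dimethyloxirane-2-carbaldehyde
Product: 23 (1(10)E,4Z)-3β-(tert-butyldimethylsilyloxy)-8β-[(2R,3S)-2,3-dimethyloxirane-2-carbonyloxy]-12-(triisopropylsilyloxy)-7αH-germacra-1(10),4,11(13)-trien-6α-ol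
Conditions: SmI2 (0.3 equiv), 22 (4 equiv), THF, −10 °C
Reagents that add atoms: none
Why: Evans–Tishchenko reduction: the aldehyde is bound to O8 and its formyl hydrogen is passed to C6 inside a chelate of trivalent samarium. This gives the 1,3-anti diol (C6, R) with the acyl group left on O8 and O6 free; the non-enolizable aldehyde suits this role.

Step 15
Reactants: 23 (1(10)E,4Z)-3β-(tert-butyldimethylsilyloxy)-8β-[(2R,3S)-2,3-dimethyloxirane-2-carbonyloxy]-12-(triisopropylsilyloxy)-7αH-germacra-1(10),4,11(13)-trien-6α-ol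
Product: 24 (1(10)E,4Z)-8β-[(2R,3S)-2,3-dimethyloxirane-2-carbonyloxy]-7αH-germacra-1(10),4,11(13)-triene-3β,6α,12-triol
Conditions: HF·pyridine, pyridine, THF, 0 °C to rt
Reagents that add atoms: none
Why: Buffered fluoride removes both silyl ethers; the mildly acidic, non-basic medium should avoid migration of the acyl group from O8 to O6 and spare the ester-deactivated oxirane.

Step 16
Reactants: 24 (1(10)E,4Z)-8β-[(2R,3S)-2,3-dimethyloxirane-2-carbonyloxy]-7αH-germacra-1(10),4,11(13)-triene-3β,6α,12-triol
Product: 27 (1(10)E,4Z)-8β-[(2R,3S)-2,3-dimethyloxirane-2-carbonyloxy]-3β-hydroxygermacra-1(10),4,11(13)-trien-6α,12-olide, via hydroxy enal 25 (not isolated), via lactol 26 (not isolated)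
Conditions: TEMPO (cat.), PhI(OAc)2, CH2Cl2, rt
Reagents that add atoms: none
Why: Oxoammonium oxidation is selective for the primary allylic alcohol; the enal is trapped by O6 as the five-membered lactol, which is oxidized on to the α-methylene lactone. O8 is acylated and cannot compete, and the secondary C3 alcohol reacts much more slowly.

Step 17
Reactants: 27 (1(10)E,4Z)-8β-[(2R,3S)-2,3-dimethyloxirane-2-carbonyloxy]-3β-hydroxygermacra-1(10),4,11(13)-trien-6α,12-olide
Product: 28 (1(10)E,4Z)-8β-[(2R,3S)-2,3-dimethyloxirane-2-carbonyloxy]-3β-(3-methylbutanoyloxy)germacra-1(10),4,11(13)-trien-6α,12-olide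
Conditions: 3-methylbutanoyl chloride, pyridine, DMAP (cat.), CH2Cl2, 0 °C
Reagents that add atoms: 3-methylbutanoyl chloride, CC(C)CC(Cl)=O
Why: Acylation of the only free hydroxyl under mild base; C3 keeps its configuration.

Step 18
Reactants: 28 (1(10)E,4Z)-8β-[(2R,3S)-2,3-dimethyloxirane-2-carbonyloxy]-3β-(3-methylbutanoyloxy)germacra-1(10),4,11(13)-trien-6α,12-olide
Product: 29 target, (1R,10R)-1,10-epoxide of 28
Conditions: mCPBA, NaHCO3, CH2Cl2, 0 °C
Reagents that add atoms: 3-chloroperoxybenzoic acid, OOC(=O)c1cccc(Cl)c1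
Why: Prilezhaev epoxidation of the only electron-rich alkene; C4=C5 is deactivated by two allylic acyloxy groups and C11=C13 is conjugated. The E-alkene stands across the ring with C14 on the β side, so attack from the outer face should give the 1β,10α (1R,10R) trans-epoxide.

## Compound list

1 | (S)-carvone, (5S)-2-methyl-5-(prop-1-en-2-yl)cyclohex-2-en-1-one | CC1=CC[C@@H](CC1=O)C(C)=C | starting material
2 | (1S,4S,6S)-1-methyl-4-(prop-1-en-2-yl)-7-oxabicyclo[4.1.0]heptan-2-one | O=C1C[C@@H](C(C)=C)C[C@@H]2O[C@]12C | intermediate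
3 | epoxy hydrazone (hydrazone of 2) | NN=C1C[C@@H](C(C)=C)C[C@@H]2O[C@]12C | intermediate
4 | (1S,5R)-trans-carveol, (1S,5R)-2-methyl-5-(prop-1-en-2-yl)cyclohex-2-en-1-ol | CC1=CC[C@H](C[C@@H]1O)C(C)=C | intermediate
5 | tert-butyldimethylsilyl ether of (1S,5R)-trans-carveol | CC1=CC[C@H](C[C@@H]1O[Si](C)(C)C(C)(C)C)C(C)=C | intermediate
6 | (4S,6R)-4-(tert-butyldimethylsilyloxy)-3-methyl-6-(prop-1-en-2-yl)cyclohex-2-en-1-one | CC1=CC(=O)[C@H](C[C@@H]1O[Si](C)(C)C(C)(C)C)C(C)=C | intermediate
7 | 2-bromoprop-2-en-1-ol | OCC(Br)=C | starting material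
8 | (2-bromoprop-2-en-1-yloxy)tri(propan-2-yl)silane | C=C(Br)CO[Si](C(C)C)(C(C)C)C(C)C | intermediate
9 | tert-butoxy(chloro)diphenylsilane | Cl[Si](OC(C)(C)C)(c1ccccc1)c1ccccc1 | starting material
10 | tert-butoxy(ethynyl)diphenylsilane | C#C[Si](OC(C)(C)C)(c1ccccc1)c1ccccc1 | intermediate
11 | tert-butoxy(diphenyl)[3-(triisopropylsilyloxymethyl)but-3-en-1-ynyl]silane | C=C(CO[Si](C(C)C)(C(C)C)C(C)C)C#C[Si](OC(C)(C)C)(c1ccccc1)c1ccccc1 | intermediate
12 | tert-butoxy(diphenyl)[(1E)-2-(tributylstannyl)-3-(triisopropylsilyloxymethyl)buta-1,3-dienyl]silane (Si trans to Sn) | CCCC[Sn](CCCC)(CCCC)/C(=C/[Si](OC(C)(C)C)(c1ccccc1)c1ccccc1)C(=C)CO[Si](C(C)C)(C(C)C)C(C)C | intermediate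
13 | dienyllithium from 12 | [Li]/C(=C/[Si](OC(C)(C)C)(c1ccccc1)c1ccccc1)C(=C)CO[Si](C(C)C)(C(C)C)C(C)C | intermediate
14 | dienylcerium dichloride from 13 | Cl[Ce](Cl)/C(=C/[Si](OC(C)(C)C)(c1ccccc1)c1ccccc1)C(=C)CO[Si](C(C)C)(C(C)C)C(C)C | intermediate
15 | (1R,4S,6R)-1-[(1E)-1-(tert-butoxydiphenylsilyl)-3-(triisopropylsilyloxymethyl)buta-1,3-dien-2-yl]-4-(tert-butyldimethylsilyloxy)-3-methyl-6-(prop-1-en-2-yl)cyclohex-2-en-1-ol | CC1=C[C@](O)(/C(=C/[Si](OC(C)(C)C)(c2ccccc2)c2ccccc2)C(=C)CO[Si](C(C)C)(C(C)C)C(C)C)[C@H](C[C@@H]1O[Si](C)(C)C(C)(C)C)C(C)=C | intermediate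
16 | potassium alkoxide of 15 | [K+].CC1=C[C@]([O-])(/C(=C/[Si](OC(C)(C)C)(c2ccccc2)c2ccccc2)C(=C)CO[Si](C(C)C)(C(C)C)C(C)C)[C@H](C[C@@H]1O[Si](C)(C)C(C)(C)C)C(C)=C | intermediate
17 | potassium enolate of 18 (C6=C7 enolate, C5 trans to C8) | [K+].[O-]/C1=C(/C(=C)CO[Si](C(C)C)(C(C)C)C(C)C)\[C@H]([Si](OC(C)(C)C)(c2ccccc2)c2ccccc2)C/C(C)=C/C[C@H](O[Si](C)(C)C(C)(C)C)/C(C)=C\1 | intermediate
18 | (1(10)E,4Z)-8β-(tert-butoxydiphenylsilyl)-3β-(tert-butyldimethylsilyloxy)-12-(triisopropylsilyloxy)-7αH-germacra-1(10),4,11(13)-trien-6-one | O=C1/C=C(/C)[C@@H](O[Si](C)(C)C(C)(C)C)C/C=C(C)/C[C@@H]([Si](OC(C)(C)C)(c2ccccc2)c2ccccc2)[C@H]1C(=C)CO[Si](C(C)C)(C(C)C)C(C)C | intermediate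
19 | (1(10)E,4Z)-3β-(tert-butyldimethylsilyloxy)-8β-hydroxy-12-(triisopropylsilyloxy)-7αH-germacra-1(10),4,11(13)-trien-6-one | O=C1/C=C(/C)[C@@H](O[Si](C)(C)C(C)(C)C)C/C=C(C)/C[C@@H](O)[C@H]1C(=C)CO[Si](C(C)C)(C(C)C)C(C)C | intermediate
20 | (E)-2-methylbut-2-en-1-ol | C/C=C(\C)CO | starting material
21 | [(2S,3S)-2,3-dimethyloxiran-2-yl]methanol | OC[C@]1(C)O[C@H]1C | intermediate
22 | (2R,3S)-2,3-dimethyloxirane-2-carbaldehyde | O=C[C@]1(C)O[C@H]1C | intermediate
23 | (1(10)E,4Z)-3β-(tert-butyldimethylsilyloxy)-8β-[(2R,3S)-2,3-dimethyloxirane-2-carbonyloxy]-12-(triisopropylsilyloxy)-7αH-germacra-1(10),4,11(13)-trien-6α-ol | O[C@@H]1/C=C(/C)[C@@H](O[Si](C)(C)C(C)(C)C)C/C=C(C)/C[C@@H](OC(=O)[C@]2(C)O[C@H]2C)[C@H]1C(=C)CO[Si](C(C)C)(C(C)C)C(C)C | intermediate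
24 | (1(10)E,4Z)-8β-[(2R,3S)-2,3-dimethyloxirane-2-carbonyloxy]-7αH-germacra-1(10),4,11(13)-triene-3β,6α,12-triol | O[C@@H]1/C=C(/C)[C@@H](O)C/C=C(C)/C[C@@H](OC(=O)[C@]2(C)O[C@H]2C)[C@H]1C(=C)CO | intermediate
25 | hydroxy enal (12-aldehyde of 24) | O[C@@H]1/C=C(/C)[C@@H](O)C/C=C(C)/C[C@@H](OC(=O)[C@]2(C)O[C@H]2C)[C@H]1C(=C)C=O | intermediate
26 | lactol (6α,12-hemiacetal of 25) | C=C1C(O)O[C@@H]2/C=C(/C)[C@@H](O)C/C=C(C)/C[C@@H](OC(=O)[C@]3(C)O[C@H]3C)[C@@H]12 | intermediate
27 | (1(10)E,4Z)-8β-[(2R,3S)-2,3-dimethyloxirane-2-carbonyloxy]-3β-hydroxygermacra-1(10),4,11(13)-trien-6α,12-olide | C=C1C(=O)O[C@@H]2/C=C(/C)[C@@H](O)C/C=C(C)/C[C@@H](OC(=O)[C@]3(C)O[C@H]3C)[C@@H]12 | intermediate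
28 | (1(10)E,4Z)-8β-[(2R,3S)-2,3-dimethyloxirane-2-carbonyloxy]-3β-(3-methylbutanoyloxy)germacra-1(10),4,11(13)-trien-6α,12-olide | C=C1C(=O)O[C@@H]2/C=C(/C)[C@@H](OC(=O)CC(C)C)C/C=C(C)/C[C@@H](OC(=O)[C@]3(C)O[C@H]3C)[C@@H]12 | intermediate
29 | CNP0167461.4, (1R,10R)-1,10-epoxide of 28 | C=C1C(=O)O[C@@H]2/C=C(/C)[C@@H](OC(=O)CC(C)C)C[C@H]3O[C@]3(C)C[C@@H](OC(=O)[C@]3(C)O[C@H]3C)[C@@H]12 | target

## Step count and least certain steps

Total step count: 18. Longest linear sequence: 12 steps (steps 1–4, 9–11 and 14–18); steps 5–8 and 12–13 are side branches.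

Step 10 (key step). The shift may be slowed by crowding of the chair by the silyl and dienyl groups. Prolonged exposure to the base could then lead to decomposition of the alkoxide or to proton exchange at C7 of the enolate. Participation of the ring alkene is a further escape. Fallback, from 15 back to 18: a neutral variant in which the protonation is a separate operation. Carbinol 15 would be silylated (TMS-imidazole) to the trimethylsilyl ether F1. F1 would be heated in degassed toluene at about 150 °C, below the temperature at which the 1(10),4-diene of the product would itself rearrange, to give the trimethylsilyl enol ether F2. F2 would be cleaved with K2CO3 in MeOH at −20 °C, with protonation from the outer face, to 18.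

Step 4. The oxidant may also attack the allylic positions of the isopropenyl group or the C–H next to the silyl ether, and the enone may over-oxidize, so that the conversion to 6 is low. Fallback, from 5 back to 6: a two-step formal allylic oxidation. Singlet-oxygen ene reaction (O2, tetraphenylporphyrin, light) on the ring alkene would give the tertiary allylic hydroperoxide F3, which PPh3 would reduce to the tertiary allylic alcohol F4 (either epimer serves). Babler–Dauben oxidative transposition with pyridinium chlorochromate would then give 6.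

Step 11. Under the weakly basic peroxide the new β-hydroxy ketone may undergo retro-aldol cleavage or dehydration, and the C11=C13 alkene may move into conjugation through enolization at C7. Fallback, from 18 back to 19: the ketone is taken out of the way during the oxidation. Luche reduction (NaBH4, CeCl3) of 18 would give the allylic alcohol F5 (both C6 epimers serve). Tamao oxidation would give the diol F6. MnO2, which oxidizes only the allylic hydroxyl, would return 19 under neutral conditions.

Step 14. SmI2 may open the α,β-epoxy aldehyde reductively, or the α-quaternary aldehyde may be too hindered for the hydride transfer, so that the reduction stalls or the acyl group migrates. Fallback, from 19 back to 24: the acyl group is brought in by esterification instead. Evans–Tishchenko reduction with acetaldehyde would give the acetate F7. TESOTf and 2,6-lutidine would give the triethylsilyl ether F8, and iBu2AlH at −78 °C the C8 alcohol F9. Pinnick oxidation of 22 (NaClO2, NaH2PO4, 2-methylbut-2-ene) would give the epoxy acid F10. Yamaguchi esterification of F9 with F10 would give the ester F11, and HF·pyridine would remove the three silyl groups to give 24.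

Step 18. Facial selectivity may be poor if both planar-chiral conformers of the E-alkene are populated, and some epoxidation of C4=C5 may compete. Fallback, from 28 back to 29: catalyst control in place of substrate control. Shi epoxidation with the D-fructose-derived ketone and KHSO5 (as Oxone) in buffered MeCN/dimethoxymethane–water at 0 °C is expected by the spiro transition-state model to give the (1R,10R) epoxide of an E-trisubstituted alkene; it makes no new compound (F0).

Further compounds

F1 | step 10 | trimethylsilyl ether of 15 | CC1=C[C@](O[Si](C)(C)C)(/C(=C/[Si](OC(C)(C)C)(c2ccccc2)c2ccccc2)C(=C)CO[Si](C(C)C)(C(C)C)C(C)C)[C@H](C[C@@H]1O[Si](C)(C)C(C)(C)C)C(C)=C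
F2 | step 10 | trimethylsilyl enol ether of 18 (C6=C7, C5 trans to C8) | C[Si](C)(C)O/C1=C(/C(=C)CO[Si](C(C)C)(C(C)C)C(C)C)\[C@H]([Si](OC(C)(C)C)(c2ccccc2)c2ccccc2)C/C(C)=C/C[C@H](O[Si](C)(C)C(C)(C)C)/C(C)=C\1
F3 | step 4 | tertiary allylic hydroperoxide from 5 (carbinol carbon not defined) | CC1(OO)C=C[C@H](C[C@@H]1O[Si](C)(C)C(C)(C)C)C(C)=C
F4 | step 4 | tertiary allylic alcohol from F3 (carbinol carbon not defined) | CC1(O)C=C[C@H](C[C@@H]1O[Si](C)(C)C(C)(C)C)C(C)=C
F5 | step 11 | C6 allylic alcohol from 18 (C6 not defined) | OC1/C=C(/C)[C@@H](O[Si](C)(C)C(C)(C)C)C/C=C(C)/C[C@@H]([Si](OC(C)(C)C)(c2ccccc2)c2ccccc2)[C@H]1C(=C)CO[Si](C(C)C)(C(C)C)C(C)C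
F6 | step 11 | 6,8-diol from F5 (C6 not defined) | OC1/C=C(/C)[C@@H](O[Si](C)(C)C(C)(C)C)C/C=C(C)/C[C@@H](O)[C@H]1C(=C)CO[Si](C(C)C)(C(C)C)C(C)C
F7 | step 14 | 8β-acetate 6α-alcohol from 19 | O[C@@H]1/C=C(/C)[C@@H](O[Si](C)(C)C(C)(C)C)C/C=C(C)/C[C@@H](OC(C)=O)[C@H]1C(=C)CO[Si](C(C)C)(C(C)C)C(C)C
F8 | step 14 | 6α-triethylsilyl ether of F7 | CC[Si](CC)(CC)O[C@@H]1/C=C(/C)[C@@H](O[Si](C)(C)C(C)(C)C)C/C=C(C)/C[C@@H](OC(C)=O)[C@H]1C(=C)CO[Si](C(C)C)(C(C)C)C(C)C
F9 | step 14 | 8β-alcohol from F8 | CC[Si](CC)(CC)O[C@@H]1/C=C(/C)[C@@H](O[Si](C)(C)C(C)(C)C)C/C=C(C)/C[C@@H](O)[C@H]1C(=C)CO[Si](C(C)C)(C(C)C)C(C)C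
F10 | step 14 | (2R,3S)-2,3-dimethyloxirane-2-carboxylic acid | OC(=O)[C@]1(C)O[C@H]1C
F11 | step 14 | 8β-(2R,3S)-2,3-dimethyloxirane-2-carboxylate of F9 | CC[Si](CC)(CC)O[C@@H]1/C=C(/C)[C@@H](O[Si](C)(C)C(C)(C)C)C/C=C(C)/C[C@@H](OC(=O)[C@]2(C)O[C@H]2C)[C@H]1C(=C)CO[Si](C(C)C)(C(C)C)C(C)C
F0 | step 18 | none | none
A1 | alternative 1 | methyl (2E,6E,10Z)-2-(bromomethyl)-4,9-bis(tert-butyldimethylsilyloxy)-6,10-dimethyl-12-oxododeca-2,6,10-trienoate (C4 and C9 as C8 and C3 of 29) | O=C/C=C(/C)[C@@H](O[Si](C)(C)C(C)(C)C)C/C=C(C)/C[C@@H](O[Si](C)(C)C(C)(C)C)/C=C(/CBr)C(=O)OC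
A2 | alternative 1 | (1(10)E,4Z)-3β,8β-bis(tert-butyldimethylsilyloxy)germacra-1(10),4,11(13)-trien-6α,12-olide | C=C1C(=O)O[C@@H]2/C=C(/C)[C@@H](O[Si](C)(C)C(C)(C)C)C/C=C(C)/C[C@@H](O[Si](C)(C)C(C)(C)C)[C@@H]12
A3 | alternative 2 | 4,5-seco diene: 3-methylene-5-vinyl-γ-butyrolactone with the C8–C4 chain and a terminal isopropenyl group (C3, C6, C7, C8 as in 29) | C=C[C@H]1OC(=O)C(=C)[C@@H]1[C@H](O[Si](C)(C)C(C)(C)C)C/C(C)=C/C[C@H](O[Si](C)(C)C(C)(C)C)C(C)=C
A4 | alternative 3 | (1(10)E,4Z)-germacra-1(10),4,11(13)-trien-6α,12-olide | C=C1C(=O)O[C@@H]2/C=C(/C)CC/C=C(C)/CC[C@@H]12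
A5 | alternative 3 | (1(10)E,4Z)-3β,8β-dihydroxygermacra-1(10),4,11(13)-trien-6α,12-olide | C=C1C(=O)O[C@@H]2/C=C(/C)[C@@H](O)C/C=C(C)/C[C@@H](O)[C@@H]12
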